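**Retrosynthetic overview**

1. Ring C (the pyranone) is the lactol of an aryl β-keto aldehyde. It is made last, by a one-carbon oxidative ring expansion of the furan ring of a 3-(2-aryl-2-silyloxyethyl)benzofuran: ozonolysis of furan C2=C3, then O-to-C formyl transfer onto the side-chain CH2.
2. Enabling feature: in ring C the lactol carbon C2 sits on ring oxygen O1 and the ketone carbon C4 on ring carbon C4a. These are the two bonds that flank the C2=C3 bond of a benzofuran, so cleaving that bond leaves a formyl group on O1 and an acyl group on ring A, and the CH2 between C4 and C9 becomes C3.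
3. Stereochemistry: C9 is fixed before the key step by Noyori transfer hydrogenation of the aryl ketone. C3 and C2 arise in the key step and are funnelled by equilibration (enol and ring-chain tautomerism).
4. Benzofuran: the furan ring comes from an intramolecular Heck cyclisation of an aryl 4-oxycrotonate ether, the C8 methyl from a Negishi coupling, and ring B from an aryl Grignard addition to a Weinreb amide.
5. Ring order: ring A is bought (2-methoxyresorcinol) and O1 is introduced by C–H borylation/oxidation; then the furan ring; then ring C by expansion. Ring B is bought.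

Key step: step 11

Assumption: C2 (lactol carbon) and C3 (between the ketone and the masked aldehyde) are configurationally labile, and the (2S,3R) arrangement next to the fixed (S)-C9 is taken to be the one in which this equilibrating system rests.

**Route**

Step 1
Reactants: 1 2-methoxyresorcinol
Product: 2 2-methoxy-1,3-bis(triisopropylsilyloxy)benzene
Conditions: i-Pr3SiCl, imidazole, DMF, rt
Reagents that add atoms: chlorotriisopropylsilane CC(C)[Si](Cl)(C(C)C)C(C)C
Why: Imidazole-promoted silylation of both phenols; the bulky TIPS ethers survive the base and palladium steps, screen the two ortho C–H bonds in the next step and fall to fluoride at the end.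

Step 2
Reactants: 2 2-methoxy-1,3-bis(triisopropylsilyloxy)benzene
Product: 4 4-methoxy-3,5-bis(triisopropylsilyloxy)phenol, via aryl pinacol boronate 3 (not isolated)
Conditions: [Ir(OMe)(cod)]2, 4,4'-di-tert-butyl-2,2'-bipyridine, B2pin2, THF, 80 °C; then KHSO5 (as 2KHSO5·KHSO4·K2SO4), acetone/H2O, 0 °C
Reagents that add atoms: bis(pinacolato)diboron CC1(C)OB(OC1(C)C)B1OC(C)(C)C(C)(C)O1 (boron of 3); potassium peroxymonosulfate [K+].[O-]S(=O)(=O)OO (hydroxyl oxygen of 4)
Why: Iridium-catalysed C–H borylation (Hartwig–Miyaura) is sterically controlled and should touch only C5, the one C–H bond without an ortho substituent, and the boronate is oxidised in the same flask to the phenol whose oxygen becomes O1 of the target.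

Step 3
Reactants: 4 4-methoxy-3,5-bis(triisopropylsilyloxy)phenol
Product: 5 2,6-diiodo-4-methoxy-3,5-bis(triisopropylsilyloxy)phenol
Conditions: N-iodosuccinimide, MeCN, 0 °C to rt
Reagents that add atoms: N-iodosuccinimide O=C1CCC(=O)N1I
Why: Electrophilic aromatic iodination of the electron-rich phenol at its two equivalent free ortho positions gives the handle for the furan ring at one carbon and for the C8 methyl group at the other.

Step 4
Reactants: 5 2,6-diiodo-4-methoxy-3,5-bis(triisopropylsilyloxy)phenol; 6 ethyl (E)-4-bromobut-2-enoate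
Product: 7 ethyl (E)-4-[2,6-diiodo-4-methoxy-3,5-bis(triisopropylsilyloxy)phenoxy]but-2-enoate
Conditions: K2CO3, acetone, rt
Reagents that add atoms: none
Why: Williamson ether synthesis (SN2 at the allylic bromide) with the acidic diiodophenol; K2CO3 in acetone should leave the aryl TIPS ethers intact.

Step 5
Reactants: 7 ethyl (E)-4-[2,6-diiodo-4-methoxy-3,5-bis(triisopropylsilyloxy)phenoxy]but-2-enoate
Product: 8 ethyl 2-[7-iodo-5-methoxy-4,6-bis(triisopropylsilyloxy)-1-benzofuran-3-yl]acetate
Conditions: Pd(OAc)2, PPh3, Et3N, MeCN, 80 °C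
Reagents that add atoms: none
Why: Intramolecular Heck reaction: oxidative addition into either of the two equivalent C–I bonds, 5-exo-trig carbopalladation at the β-carbon of the enoate, β-hydride elimination and shift of the exocyclic double bond into the ring should give the aromatic benzofuran-3-ylacetate, the second and now hindered C–I bond being kept for the next step.

Step 6
Reactants: 8 ethyl 2-[7-iodo-5-methoxy-4,6-bis(triisopropylsilyloxy)-1-benzofuran-3-yl]acetate
Product: 9 ethyl 2-[5-methoxy-7-methyl-4,6-bis(triisopropylsilyloxy)-1-benzofuran-3-yl]acetate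
Conditions: MeZnCl, Pd(P(t-Bu)3)2, THF, rt to 40 °C
Reagents that add atoms: methylzinc chloride C[Zn]Cl
Why: Negishi cross-coupling installs the methyl group (C8 of the target) at the hindered iodide under conditions that tolerate the ester and the silyl ethers.

Step 7
Reactants: 9 ethyl 2-[5-methoxy-7-methyl-4,6-bis(triisopropylsilyloxy)-1-benzofuran-3-yl]acetate
Product: 10 N-methoxy-N-methyl-2-[5-methoxy-7-methyl-4,6-bis(triisopropylsilyloxy)-1-benzofuran-3-yl]acetamide
Conditions: MeNH(OMe)·HCl, i-PrMgCl, THF, −20 to 0 °C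
Reagents that add atoms: N,O-dimethylhydroxylamine hydrochloride CNOC.Cl
Why: The chloromagnesium amide of N,O-dimethylhydroxylamine converts the ester directly into the Weinreb amide.

Step 8
Reactants: 10 N-methoxy-N-methyl-2-[5-methoxy-7-methyl-4,6-bis(triisopropylsilyloxy)-1-benzofuran-3-yl]acetamide; 11 (4-bromophenoxy)(tert-butyl)dimethylsilane
Product: 13 1-[4-(tert-butyldimethylsilyloxy)phenyl]-2-[5-methoxy-7-methyl-4,6-bis(triisopropylsilyloxy)-1-benzofuran-3-yl]ethan-1-one, via aryl Grignard reagent 12 (not isolated)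
Conditions: Mg, THF, 50 °C (11 to 12); then 10, THF, 0 °C to rt; aq NH4Cl
Reagents that add atoms: magnesium [Mg] (present only in 12)
Why: Addition of the aryl Grignard reagent to the Weinreb amide stops at the chelated tetrahedral adduct, so work-up should give the aryl ketone that carries ring B without over-addition.

Step 9
Reactants: 13 1-[4-(tert-butyldimethylsilyloxy)phenyl]-2-[5-methoxy-7-methyl-4,6-bis(triisopropylsilyloxy)-1-benzofuran-3-yl]ethan-1-one
Product: 14 (1S)-1-[4-(tert-butyldimethylsilyloxy)phenyl]-2-[5-methoxy-7-methyl-4,6-bis(triisopropylsilyloxy)-1-benzofuran-3-yl]ethan-1-ol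
Conditions: RuCl(p-cymene)[(S,S)-TsDPEN], HCO2H/Et3N, DMF, 40 °C
Reagents that add atoms: none
Why: Noyori asymmetric transfer hydrogenation of the aryl alkyl ketone; the (S,S)-catalyst delivers hydride to the face that gives (S)-1-aryl carbinols, which sets C9 of the target as S.

Step 10
Reactants: 14 (1S)-1-[4-(tert-butyldimethylsilyloxy)phenyl]-2-[5-methoxy-7-methyl-4,6-bis(triisopropylsilyloxy)-1-benzofuran-3-yl]ethan-1-ol
Product: 15 3-[(2S)-2-(tert-butyldimethylsilyloxy)-2-[4-(tert-butyldimethylsilyloxy)phenyl]ethyl]-5-methoxy-7-methyl-4,6-bis(triisopropylsilyloxy)-1-benzofuran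
Conditions: t-BuMe2SiOTf, 2,6-lutidine, CH2Cl2, −78 to 0 °C
Reagents that add atoms: tert-butyldimethylsilyl triflate CC(C)(C)[Si](C)(C)OS(=O)(=O)C(F)(F)F
Why: Silylation of the secondary alcohol (silyl triflate, hindered base) blocks retro-aldol and alkoxide chemistry in the key step; no stereocentre is touched.

Step 11
Reactants: 15 3-[(2S)-2-(tert-butyldimethylsilyloxy)-2-[4-(tert-butyldimethylsilyloxy)phenyl]ethyl]-5-methoxy-7-methyl-4,6-bis(triisopropylsilyloxy)-1-benzofuran
Product: 17 (2S,3R)-3-[(S)-(tert-butyldimethylsilyloxy)[4-(tert-butyldimethylsilyloxy)phenyl]methyl]-2-hydroxy-6-methoxy-8-methyl-5,7-bis(triisopropylsilyloxy)chroman-4-one, via keto formate 16 (not isolated)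
Conditions: O3, CH2Cl2, −78 °C; PPh3, −78 to 0 °C; then LiN(SiMe3)2, THF, −78 to −40 °C; aq NH4Cl
Reagents that add atoms: ozone [O-][O+]=O
Why: Proposed new method: ozone should add to the enol-ether C2=C3 bond of the benzofuran much faster than to the silylated arenes, and PPh3 reduction of the ozonide leaves aryl formate 16, in which furan C2 has become the formyl group on O1 and furan C3 the aryl ketone (C4 of the target). LiN(SiMe3)2 then deprotonates the only enolisable position, the side-chain CH2 (C3 of the target), and the lithium enolate attacks the neighbouring formate through a six-membered transition state (6-exo-trig at the formyl carbon), so the tetrahedral adduct is already the lithium alkoxide of the six-membered lactol and the five-membered ring has grown by one carbon. The closest known reaction types are the Witkop–Winterfeldt oxidation of indoles to 4-quinolones (oxidative cleavage of the five-membered ring, then closure by the ketone α-carbon onto the acyl group left on the heteroatom) and the Baker–Venkataraman O-to-C acyl transfer; ozonolysis of benzofurans to 2-(formyloxy)aryl ketones and base-mediated C-formylation of 2-hydroxyaryl ketones to 2-hydroxychromanones are each known. C9 is not touched; C3 is created on protonation of the β-keto aldehyde enolate and C2 on lactol closure, and because both are labile they should equilibrate under the bias of C9 to the 2,3-trans (2S,3R) isomer. The step needs formyl transfer to outrun attack of the amide base on the formate, β-elimination of the C9 silyloxy group and silyl migration from the ortho TIPS ether to the enolate oxygen; the intramolecular delivery to a very electrophilic formate at −78 °C, the poor leaving-group ability of a silyloxide and the bulk of TIPS should secure this.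

Step 12
Reactants: 17 (2S,3R)-3-[(S)-(tert-butyldimethylsilyloxy)[4-(tert-butyldimethylsilyloxy)phenyl]methyl]-2-hydroxy-6-methoxy-8-methyl-5,7-bis(triisopropylsilyloxy)chroman-4-one
Product: 18 (2S,3R)-2,5,7-trihydroxy-3-[(S)-hydroxy(4-hydroxyphenyl)methyl]-6-methoxy-8-methylchroman-4-one
Conditions: Bu4NF, AcOH, THF, 0 °C to rt
Reagents that add atoms: none
Why: Fluoride cleaves the two aryl TIPS ethers, the aryl TBS ether and the alkyl TBS ether, and acetic acid buffering keeps the medium near neutral so that the lactol should neither lose water to the chromone nor undergo retro-aldol cleavage; C9 is untouched and C2/C3 should stay at their equilibrium (2S,3R) configuration.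

**Compound list**

1 | 2-methoxyresorcinol | COc1c(O)cccc1O | starting material
2 | 2-methoxy-1,3-bis(triisopropylsilyloxy)benzene | COc1c(O[Si](C(C)C)(C(C)C)C(C)C)cccc1O[Si](C(C)C)(C(C)C)C(C)C | intermediate
3 | 2-[4-methoxy-3,5-bis(triisopropylsilyloxy)phenyl]-4,4,5,5-tetramethyl-1,3,2-dioxaborolane | COc1c(O[Si](C(C)C)(C(C)C)C(C)C)cc(B2OC(C)(C)C(C)(C)O2)cc1O[Si](C(C)C)(C(C)C)C(C)C | intermediate
4 | 4-methoxy-3,5-bis(triisopropylsilyloxy)phenol | COc1c(O[Si](C(C)C)(C(C)C)C(C)C)cc(O)cc1O[Si](C(C)C)(C(C)C)C(C)C | intermediate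
5 | 2,6-diiodo-4-methoxy-3,5-bis(triisopropylsilyloxy)phenol | COc1c(O[Si](C(C)C)(C(C)C)C(C)C)c(I)c(O)c(I)c1O[Si](C(C)C)(C(C)C)C(C)C | intermediate
6 | ethyl (E)-4-bromobut-2-enoate | CCOC(=O)/C=C/CBr | starting material
7 | ethyl (E)-4-[2,6-diiodo-4-methoxy-3,5-bis(triisopropylsilyloxy)phenoxy]but-2-enoate | CCOC(=O)/C=C/COc1c(I)c(O[Si](C(C)C)(C(C)C)C(C)C)c(OC)c(O[Si](C(C)C)(C(C)C)C(C)C)c1I | intermediate
8 | ethyl 2-[7-iodo-5-methoxy-4,6-bis(triisopropylsilyloxy)-1-benzofuran-3-yl]acetate | CCOC(=O)Cc1coc2c(I)c(O[Si](C(C)C)(C(C)C)C(C)C)c(OC)c(O[Si](C(C)C)(C(C)C)C(C)C)c12 | intermediate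
9 | ethyl 2-[5-methoxy-7-methyl-4,6-bis(triisopropylsilyloxy)-1-benzofuran-3-yl]acetate | CCOC(=O)Cc1coc2c(C)c(O[Si](C(C)C)(C(C)C)C(C)C)c(OC)c(O[Si](C(C)C)(C(C)C)C(C)C)c12 | intermediate
10 | N-methoxy-N-methyl-2-[5-methoxy-7-methyl-4,6-bis(triisopropylsilyloxy)-1-benzofuran-3-yl]acetamide | CON(C)C(=O)Cc1coc2c(C)c(O[Si](C(C)C)(C(C)C)C(C)C)c(OC)c(O[Si](C(C)C)(C(C)C)C(C)C)c12 | intermediate
11 | (4-bromophenoxy)(tert-butyl)dimethylsilane | CC(C)(C)[Si](C)(C)Oc1ccc(Br)cc1 | starting material
12 | [4-(tert-butyldimethylsilyloxy)phenyl]magnesium bromide | Br[Mg]c1ccc(O[Si](C)(C)C(C)(C)C)cc1 | intermediate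
13 | 1-[4-(tert-butyldimethylsilyloxy)phenyl]-2-[5-methoxy-7-methyl-4,6-bis(triisopropylsilyloxy)-1-benzofuran-3-yl]ethan-1-one | COc1c(O[Si](C(C)C)(C(C)C)C(C)C)c(C)c2occ(CC(=O)c3ccc(O[Si](C)(C)C(C)(C)C)cc3)c2c1O[Si](C(C)C)(C(C)C)C(C)C | intermediate
14 | (1S)-1-[4-(tert-butyldimethylsilyloxy)phenyl]-2-[5-methoxy-7-methyl-4,6-bis(triisopropylsilyloxy)-1-benzofuran-3-yl]ethan-1-ol | COc1c(O[Si](C(C)C)(C(C)C)C(C)C)c(C)c2occ(C[C@H](O)c3ccc(O[Si](C)(C)C(C)(C)C)cc3)c2c1O[Si](C(C)C)(C(C)C)C(C)C | intermediate
15 | 3-[(2S)-2-(tert-butyldimethylsilyloxy)-2-[4-(tert-butyldimethylsilyloxy)phenyl]ethyl]-5-methoxy-7-methyl-4,6-bis(triisopropylsilyloxy)-1-benzofuran | COc1c(O[Si](C(C)C)(C(C)C)C(C)C)c(C)c2occ(C[C@H](O[Si](C)(C)C(C)(C)C)c3ccc(O[Si](C)(C)C(C)(C)C)cc3)c2c1O[Si](C(C)C)(C(C)C)C(C)C | intermediate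
16 | 2-[(3S)-3-(tert-butyldimethylsilyloxy)-3-[4-(tert-butyldimethylsilyloxy)phenyl]propanoyl]-4-methoxy-6-methyl-3,5-bis(triisopropylsilyloxy)phenyl formate | COc1c(O[Si](C(C)C)(C(C)C)C(C)C)c(C)c(OC=O)c(C(=O)C[C@H](O[Si](C)(C)C(C)(C)C)c2ccc(O[Si](C)(C)C(C)(C)C)cc2)c1O[Si](C(C)C)(C(C)C)C(C)C | intermediate
17 | (2S,3R)-3-[(S)-(tert-butyldimethylsilyloxy)[4-(tert-butyldimethylsilyloxy)phenyl]methyl]-2-hydroxy-6-methoxy-8-methyl-5,7-bis(triisopropylsilyloxy)chroman-4-one | COc1c(O[Si](C(C)C)(C(C)C)C(C)C)c(C)c2c(c1O[Si](C(C)C)(C(C)C)C(C)C)C(=O)[C@H]([C@H](O[Si](C)(C)C(C)(C)C)c1ccc(O[Si](C)(C)C(C)(C)C)cc1)[C@@H](O)O2 | intermediate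
18 | (2S,3R)-2,5,7-trihydroxy-3-[(S)-hydroxy(4-hydroxyphenyl)methyl]-6-methoxy-8-methylchroman-4-one | COc1c(O)c(C)c2c(c1O)C(=O)[C@H]([C@H](O)c1ccc(O)cc1)[C@@H](O)O2 | target

**Step count and risks**

Total step count: 12. Longest linear sequence: 12 steps (1 to 18); the Grignard reagent 12 is made from 11 inside step 8.

Steps most likely to fail:

1. Step 11 (proposed new method). The amide base may attack the formate before the enolate does, the enolate may expel the C9 silyloxy group, or the ortho TIPS group may migrate to the enolate oxygen. The equilibrium at C3 may also not favour the 3R epimer. Fallback with known chemistry, from 15: ozonolysis and PPh3 reduction as before give 16; the formate is removed with NaHCO3 in MeOH at 0 °C to give (3S)-3-(tert-butyldimethylsilyloxy)-3-[4-(tert-butyldimethylsilyloxy)phenyl]-1-[2-hydroxy-5-methoxy-3-methyl-4,6-bis(triisopropylsilyloxy)phenyl]propan-1-one F1; intermolecular C-formylation of this 2-hydroxyaryl ketone with ethyl formate and NaH in THF (the classical entry to 2-hydroxychromanones) should then close the lactol and return to the route at 17.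

2. Step 12. While the slower alkyl and hindered aryl silyl ethers are being cleaved, the lactol may lose water to the chromone, the C3–C9 bond may break by retro-aldol reaction, the C3 epimer ratio may drift, or the lactol may re-close on the C5 oxygen. Fallback, from 15: the protecting groups are exchanged before the ring expansion. Bu4NF in THF gives 3-[(2S)-2-hydroxy-2-(4-hydroxyphenyl)ethyl]-5-methoxy-7-methyl-1-benzofuran-4,6-diol F2. Et3SiCl and imidazole in DMF give its tetrakis(triethylsilyl) ether, 5-methoxy-7-methyl-4,6-bis(triethylsilyloxy)-3-[(2S)-2-(triethylsilyloxy)-2-[4-(triethylsilyloxy)phenyl]ethyl]-1-benzofuran F3. The conditions of step 11 lead through 4-methoxy-6-methyl-3,5-bis(triethylsilyloxy)-2-[(3S)-3-(triethylsilyloxy)-3-[4-(triethylsilyloxy)phenyl]propanoyl]phenyl formate F4 to (2S,3R)-2-hydroxy-6-methoxy-8-methyl-5,7-bis(triethylsilyloxy)-3-[(S)-(triethylsilyloxy)[4-(triethylsilyloxy)phenyl]methyl]chroman-4-one F5. The four labile triethylsilyl ethers are then removed within minutes by HF·pyridine buffered with pyridine in THF at 0 °C, and the sequence returns at 18.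

3. Step 5. Zerovalent palladium may insert into the second C–I bond that remains in the product, leading to hydrodeiodination or intermolecular Heck oligomers. Fallback, from 4: the methyl group is introduced before the cyclisation. Ortho-formylation (MgCl2, Et3N, paraformaldehyde, MeCN, reflux) gives 2-hydroxy-5-methoxy-4,6-bis(triisopropylsilyloxy)benzaldehyde F6. Hydrogenolysis (H2, Pd/C, EtOAc/AcOH) gives 4-methoxy-2-methyl-3,5-bis(triisopropylsilyloxy)phenol F7. N-iodosuccinimide gives 6-iodo-4-methoxy-2-methyl-3,5-bis(triisopropylsilyloxy)phenol F8. Alkylation with 6 (K2CO3, acetone) gives ethyl (E)-4-[2-iodo-4-methoxy-6-methyl-3,5-bis(triisopropylsilyloxy)phenoxy]but-2-enoate F9. The Heck cyclisation of step 5, now on a single C–I bond, returns to the route at 9.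

Further compounds

F1 | step 11 | (3S)-3-(tert-butyldimethylsilyloxy)-3-[4-(tert-butyldimethylsilyloxy)phenyl]-1-[2-hydroxy-5-methoxy-3-methyl-4,6-bis(triisopropylsilyloxy)phenyl]propan-1-one | COc1c(O[Si](C(C)C)(C(C)C)C(C)C)c(C)c(O)c(C(=O)C[C@H](O[Si](C)(C)C(C)(C)C)c2ccc(O[Si](C)(C)C(C)(C)C)cc2)c1O[Si](C(C)C)(C(C)C)C(C)C
F2 | step 12 | 3-[(2S)-2-hydroxy-2-(4-hydroxyphenyl)ethyl]-5-methoxy-7-methyl-1-benzofuran-4,6-diol | COc1c(O)c(C)c2occ(C[C@H](O)c3ccc(O)cc3)c2c1O
F3 | step 12 | 5-methoxy-7-methyl-4,6-bis(triethylsilyloxy)-3-[(2S)-2-(triethylsilyloxy)-2-[4-(triethylsilyloxy)phenyl]ethyl]-1-benzofuran | COc1c(O[Si](CC)(CC)CC)c(C)c2occ(C[C@H](O[Si](CC)(CC)CC)c3ccc(O[Si](CC)(CC)CC)cc3)c2c1O[Si](CC)(CC)CC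
F4 | step 12 | 4-methoxy-6-methyl-3,5-bis(triethylsilyloxy)-2-[(3S)-3-(triethylsilyloxy)-3-[4-(triethylsilyloxy)phenyl]propanoyl]phenyl formate | COc1c(O[Si](CC)(CC)CC)c(C)c(OC=O)c(C(=O)C[C@H](O[Si](CC)(CC)CC)c2ccc(O[Si](CC)(CC)CC)cc2)c1O[Si](CC)(CC)CC
F5 | step 12 | (2S,3R)-2-hydroxy-6-methoxy-8-methyl-5,7-bis(triethylsilyloxy)-3-[(S)-(triethylsilyloxy)[4-(triethylsilyloxy)phenyl]methyl]chroman-4-one | COc1c(O[Si](CC)(CC)CC)c(C)c2c(c1O[Si](CC)(CC)CC)C(=O)[C@H]([C@H](O[Si](CC)(CC)CC)c1ccc(O[Si](CC)(CC)CC)cc1)[C@@H](O)O2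
F6 | step 5 | 2-hydroxy-5-methoxy-4,6-bis(triisopropylsilyloxy)benzaldehyde | COc1c(O[Si](C(C)C)(C(C)C)C(C)C)cc(O)c(C=O)c1O[Si](C(C)C)(C(C)C)C(C)C
F7 | step 5 | 4-methoxy-2-methyl-3,5-bis(triisopropylsilyloxy)phenol | COc1c(O[Si](C(C)C)(C(C)C)C(C)C)cc(O)c(C)c1O[Si](C(C)C)(C(C)C)C(C)C
F8 | step 5 | 6-iodo-4-methoxy-2-methyl-3,5-bis(triisopropylsilyloxy)phenol | COc1c(O[Si](C(C)C)(C(C)C)C(C)C)c(I)c(O)c(C)c1O[Si](C(C)C)(C(C)C)C(C)C
F9 | step 5 | ethyl (E)-4-[2-iodo-4-methoxy-6-methyl-3,5-bis(triisopropylsilyloxy)phenoxy]but-2-enoate | CCOC(=O)/C=C/COc1c(I)c(O[Si](C(C)C)(C(C)C)C(C)C)c(OC)c(O[Si](C(C)C)(C(C)C)C(C)C)c1C
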